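1. The problem posed 5 questions: one order of the set-ups and a yield of target for each.

| setting | east | west | south | south-west |
|---|---|---|---|---|
| starting material | 20 mM | 20 mM (fed, over 8.00 h) | 20 mM | 20 mM |
| reagent | 30.0 mM | 30.0 mM | 30.0 mM | 30.0 mM |
| initiator | 0.15 mM | 0.15 mM | 0.15 mM | 0.15 mM |
| remark | a single well-mixed tank run continuously and read at steady state, 80.0 h in it on average | all but starting material at the start; starting material goes in evenly over 8.00 h, the run ends at 8.0 h | a closed flask charged with all of it at once and left for 8.0 h | a single well-mixed tank run continuously and read at steady state, 8.0 h in it on average |
| time |  | 8.0 h | 8.0 h |  |

- order of the set-ups by the amount of target at the outlet or at the end, in percent of the starting material put in, highest first (east / west / south / south-west)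
- amount of target at the outlet or at the end, in percent of the starting material put in, east
- amount of target at the outlet or at the end, in percent of the starting material put in, west
- amount of target at the outlet or at the end, in percent of the starting material put in, south
- amount of target at the outlet or at the end, in percent of the starting material put in, south-west

- in percentages every species weighs as the starting material in it: one ended chains counts as two
- two of one species on the left: rate k times its square, two consumed each time
- the stated concentrations are those of everything mixed, before any reaction; amounts are the same in each set-up
- the feed brings no volume worth counting
- run time (west): 8.0 h

    initiator → 2 initiating radical (k1 = 2.49 × 10⁻⁵ s⁻¹)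
    starting material + initiating radical → capped initiator + first chain carrier (k2 = 4.51 × 10⁵ M⁻¹ s⁻¹)
    reagent + first chain carrier ⇌ target + second chain carrier (K3 = 0.441, k3 = 4040 M⁻¹ s⁻¹)
    starting material + second chain carrier → released group + first chain carrier (k4 = 62400 M⁻¹ s⁻¹)
    2 first chain carrier → ended chains (k5 = 3 × 10⁶ M⁻¹ s⁻¹)
    target ⇌ isomer of the product (K6 = 2.5, k6 = 7.50 × 10⁻⁵ s⁻¹)

2. I began with what happens to target once it exists. It turns into isomer and back by first-order steps, so in this pair of steps, at fixed target plus isomer, its excess over equilibrium decays exponentially, at the sum of the forward and back rate constants.

3. The inverse of that sum came to 2.65 h. I called this the drift time, the time in which the excess of target over equilibrium falls by a factor of e. At equilibrium, target is 28.6% of target plus isomer.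

4. I integrated that decay in closed form over the age of the target. In a steady tank, the surviving excess is the inverse of one plus residence time over drift time. Even dosing averages the decay over the dosing time. Taking target as born when its starting material arrives, I reckoned target as a share of target plus isomer: west 51.0%, south-west 46.3% and east 30.9%.

5. South needed a birth time for its target. Balancing initiation against termination put first chain carrier near 3.53 × 10⁻⁵ mM. At the forward rate of its reaction with the charged reagent, my estimate for turning over the charge of starting material was 1.30 h, which is shorter than the run. I took the birth of target as the middle of that span, and the south share came to 33.0%.

6. My shares fell in the order west, south-west, south, east. They are shares of target plus isomer, and I did not reckon how much was converted in west or in the tanks.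

7. The forecast gave west > south-west > south > east, with 30.2% for east, 46.8% for west, 33.8% for south and 42.9% for south-west. Its ground for west was: “Feeding evenly keeps the target young and gives the highest yield”. Its order matched mine, but its numbers differed from my shares.

8. The simulation gave west > south-west > south > east, with 30.2% for east, 46.5% for west, 33.9% for south and 42.9% for south-west.

9. In west, the half-life of target by the forward step at 3.87 h was 2.6 h, shorter than the 8.00 h of dosing, and the end readings put target at 50.2% of target plus isomer, beside my 51.0%. South read 52.9% target and 46.4% isomer at 4.00 h; a further 4.00 h reckoned with the drift time gives 33.8% target, and south stood at 33.9% at 8.00 h.

(Its constants come from no measurement; the rest is arithmetic.)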